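**Retrosynthetic overview**
1. Target 23 ⇐ ketone 22 (equatorial MeMgBr addition) ⇐ bridged β-keto lactone 20 (hydrolysis, decarboxylation).
2. 20 ⇐ ring-A bromo keto ester 19 carrying a bridgehead-tethered norbornene: oxidative radical cyclisation closes ring B, and a Wagner–Meerwein 1,2-shift turns the bicyclo[2.2.1]heptene into the isomeric norbornane (the attacked alkene carbon becomes the one-carbon bridge; the C–O bond forms exo).
3. 19 ⇐ acyclic E-alkene β-keto ester 18 by bromonium-initiated cyclisation (ring A, C–Br and the quaternary methyl centre).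
4. 18 ⇐ bridgehead butynyl norbornene 15 (carboalumination/conjugate addition, then carbomethoxylation).
5. 15 ⇐ (S)-cryptone 4 (from 3-methylbutanal and methyl vinyl ketone) by β-substitution and a one-carbon radical bridge. Ring order: cyclohexenone → norbornene → ring A → ring B together with the rearranged norbornane.

Assumption: the epimerisable CH between ketone and ester in 19 is drawn as one epimer; it becomes planar in step 12 and is reset in step 13.

**Route**

Step 1
Reactants: 1 3-methylbutanal; 2 but-3-en-2-one (methyl vinyl ketone)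
Product: 4 (S)-4-isopropylcyclohex-2-en-1-one [(S)-cryptone], via keto aldehyde 3 (not isolated)
Conditions: (S)-α,α-diphenylprolinol methyl ether (5 mol %), ethyl 3,4-dihydroxybenzoate (20 mol %), neat, 4 °C; then LiOH (cat.), i-PrOH, rt
Reagents that add atoms: none
Why: Enamine-catalysed asymmetric Michael addition of the aldehyde to the enone sets the isopropyl-bearing stereocentre as (S), and the intramolecular aldol condensation (Robinson annulation) that follows closes the cyclohexenone without touching it.

Step 2
Reactants: 5 4-bromobut-1-yne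
Product: 6 (4-bromobut-1-yn-1-yl)trimethylsilane
Conditions: n-BuLi, THF, −78 °C; TMSCl, −78 °C → rt
Reagents that add atoms: chlorotrimethylsilane, C[Si](C)(C)Cl
Why: Deprotonation of the terminal alkyne at −78 °C is faster than attack on the primary bromide, so C-silylation of the lithium acetylide protects the alkyne; no stereocentre is involved.

Step 3
Reactants: 4 (S)-cryptone; 6 (4-bromobut-1-yn-1-yl)trimethylsilane
Product: 9 (S)-4-isopropyl-3-[4-(trimethylsilyl)but-3-yn-1-yl]cyclohex-2-en-1-one, via Grignard reagent 7 (not isolated), via silyl enol ether 8 (not isolated)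
Conditions: 6, Mg, THF, rt; CuBr·SMe2 (10 mol %), TMSCl, 4, −78 °C; then Pd(OAc)2 (10 mol %), O2 (1 atm), DMSO, 60 °C
Reagents that add atoms: none
Why: Copper-catalysed conjugate addition of the Grignard reagent (trapped as the silyl enol ether) followed by Saegusa–Ito dehydrogenation re-forms the enone with the side chain on the β-carbon; the isopropyl stereocentre is untouched and the transient β-stereocentre is erased.

Step 4
Reactants: 9 β-substituted cryptone
Product: 10 (4S)-6-(hydroxymethyl)-4-isopropyl-3-[4-(trimethylsilyl)but-3-yn-1-yl]cyclohex-2-en-1-one (hydroxymethyl trans to isopropyl)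
Conditions: LiN(i-Pr)2, THF, −78 °C; monomeric CH2O (THF solution), −78 °C; aq. NH4Cl
Reagents that add atoms: formaldehyde, C=O
Why: Kinetic deprotonation at the α′-methylene gives the cross-conjugated dienolate, whose aldol addition to formaldehyde occurs on the face away from the isopropyl group and so sets the new stereocentre trans to it.

Step 5
Reactants: 10 hydroxymethyl enone
Product: 11 (4S)-6-(iodomethyl)-4-isopropyl-3-[4-(trimethylsilyl)but-3-yn-1-yl]cyclohex-2-en-1-one (iodomethyl trans to isopropyl)
Conditions: I2, PPh3, imidazole, CH2Cl2, 0 °C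
Reagents that add atoms: iodine, II
Why: Appel-type iodination converts the primary alcohol into the iodide under near-neutral conditions, so the β-substituted ketone neither eliminates nor epimerises.

Step 6
Reactants: 11 iodomethyl enone
Product: 12 5-endo-isopropyl-4-[4-(trimethylsilyl)but-3-yn-1-yl]bicyclo[2.2.1]heptan-2-one
Conditions: Bu3SnH (slow addition), AIBN (10 mol %), PhH, 80 °C, 0.01 M
Reagents that add atoms: none
Why: In this tin hydride-mediated intramolecular Giese cyclisation the primary radical adds across the ring to the enone β-carbon, creating the one-carbon bridge and the quaternary bridgehead; because the radical arm is trans to isopropyl, the isopropyl group ends endo (anti to the new bridge).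

Step 7
Reactants: 12 bicyclic ketone
Product: 13 5-endo-isopropyl-4-[4-(trimethylsilyl)but-3-yn-1-yl]bicyclo[2.2.1]hept-2-en-2-yl trifluoromethanesulfonate
Conditions: KN(SiMe3)2, THF, −78 °C; PhNTf2, −78 → 0 °C
Reagents that add atoms: N-phenylbis(trifluoromethanesulfonimide), O=S(=O)(N(c1ccccc1)S(=O)(=O)C(F)(F)F)C(F)(F)F
Why: The ketone can enolise only toward its methylene (the other α-carbon is a bridgehead), so O-triflation of the potassium enolate gives a single enol triflate and no stereocentre is affected.

Step 8
Reactants: 13 enol triflate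
Product: 15 1-(but-3-yn-1-yl)-6-endo-isopropylbicyclo[2.2.1]hept-2-ene, via silylalkyne 14 (not isolated)
Conditions: Pd(OAc)2 (5 mol %), PPh3 (10 mol %), Bu3N, HCO2H, DMF, 60 °C; then K2CO3 (cat.), MeOH, rt
Reagents that add atoms: none
Why: Palladium-catalysed formate reduction of the enol triflate places the strained alkene next to the substituted bridgehead, and base-catalysed methanolysis then removes the alkynyl silyl group; no stereocentre is affected.

Step 9
Reactants: 15 butynyl norbornene; 2 but-3-en-2-one
Product: 17 (E)-8-(6-endo-isopropylbicyclo[2.2.1]hept-2-en-1-yl)-6-methyloct-5-en-2-one, via alkenylalane 16 (not isolated)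
Conditions: Me3Al (2.5 equiv), Cp2ZrCl2 (25 mol %), CH2Cl2, 0 °C → rt; then CuBr·SMe2 (10 mol %), 2, THF, −15 °C; aq. NH4Cl
Reagents that add atoms: trimethylaluminium, C[Al](C)C
Why: Negishi zirconium-catalysed syn-carboalumination of the terminal alkyne gives the E-alkenylalane, and its copper-catalysed conjugate addition to the enone proceeds with retention, fixing the E-trisubstituted alkene.

Step 10
Reactants: 17 methyl ketone
Product: 18 methyl (E)-9-(6-endo-isopropylbicyclo[2.2.1]hept-2-en-1-yl)-7-methyl-3-oxonon-6-enoate
Conditions: NaH, (MeO)2CO, THF, reflux; aq. NH4Cl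
Reagents that add atoms: dimethyl carbonate, COC(=O)OC
Why: Claisen-type C-acylation with dimethyl carbonate is driven by formation of the stabilised β-keto ester enolate and therefore takes place at the methyl group; no stereocentre is formed.

Step 11
Reactants: 18 β-keto ester
Product: 19 methyl 3-bromo-2-methyl-6-oxo-2-[2-(6-endo-isopropylbicyclo[2.2.1]hept-2-en-1-yl)ethyl]cyclohexane-1-carboxylate (Br equatorial and cis to the ring methyl)
Conditions: DBDMH (0.55 equiv), 3,3′-bis(2,4,6-triisopropylphenyl)-BINOL N-triflyl thiophosphoramide (10 mol %, enantiomer selected for the configuration shown), toluene/CH2Cl2 4:1, −78 °C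
Reagents that add atoms: 1,3-dibromo-5,5-dimethylhydantoin, CC1(C)N(Br)C(=O)N(Br)C1=O
Why: Proposed new method: the chiral Lewis-basic thiophosphoramide transfers Br+ to one face of the electron-rich E-trisubstituted alkene (faster than to the strained disubstituted alkene), and the keto ester enol carbon closes ring A through a chair transition state by anti addition, which sets the C–Br centre and the quaternary methyl centre under catalyst control; the closest known reactions are catalytic enantioselective bromonium cyclisations of aryl-terminated polyenes and racemic bromonium cyclisations of polyenes.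

Step 12
Reactants: 19 bromo keto ester
Product: 20 bridged β-keto δ-lactone (full tetracyclic skeleton; the lactone links the ring-A/ring-B fusion carbon to the exo oxygen on the norbornane)
Conditions: Mn(OAc)3·2H2O (2.2 equiv), Cu(OTf)2 (20 mol %), AcOH, 50 °C
Reagents that add atoms: none
Why: Proposed new method: the tertiary α-keto ester radical generated by trivalent manganese adds 6-exo to the exo face of the norbornene, divalent copper (regenerated by trivalent manganese) oxidises the secondary 2-norbornyl radical to the σ-bridged cation, a Wagner–Meerwein 1,2-shift of the adjacent ring CH2 makes the attacked carbon the one-carbon bridge, and the axial ester carbonyl traps the new cation on the exo face with loss of methyl acetate, which sets the bridging CH, the new bridgehead and the exo C–O stereocentres from the fixed bicyclic core; the closest known reactions are Mn(OAc)3/copper-mediated oxidative cyclisations of β-keto esters ending in lactones and the rearranged exo-2/syn-7 adducts of electrophiles with norbornene.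

Step 13
Reactants: 20 β-keto lactone
Product: 22 bromo keto alcohol (ring-A ketone; free exo secondary alcohol), via keto acid 21 (not isolated)
Conditions: LiOH, THF/H2O 3:1, rt; then 1 M HCl, 45 °C
Reagents that add atoms: none
Why: Saponification of the lactone and acid-promoted decarboxylation of the β-keto acid free the exo alcohol, and the new α-CH equilibrates through the enol to the more stable trans ring fusion (H axial), fixing that stereocentre under thermodynamic control.

Step 14
Reactants: 22 bromo keto alcohol
Product: 23 target (CNP0317598.2)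
Conditions: MeMgBr (4 equiv), CeCl3, THF, −78 → 0 °C; aq. NH4Cl
Reagents that add atoms: methylmagnesium bromide, C[Mg]Br
Why: 1,2-Addition of the methyl organometallic to the cyclohexanone comes from the equatorial direction because the axial path is blocked by the 1,3-diaxial angular methyl group, giving the axial tertiary alcohol (OH cis to the angular methyl).

**Compound list**
1 | 3-methylbutanal | CC(C)CC=O | starting material
2 | but-3-en-2-one | CC(=O)C=C | starting material
3 | (S)-2-isopropyl-5-oxohexanal | CC(C)[C@@H](C=O)CCC(C)=O | intermediate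
4 | (S)-4-isopropylcyclohex-2-en-1-one | CC(C)[C@@H]1CCC(=O)C=C1 | intermediate
5 | 4-bromobut-1-yne | BrCCC#C | starting material
6 | (4-bromobut-1-yn-1-yl)trimethylsilane | BrCCC#C[Si](C)(C)C | intermediate
7 | [4-(trimethylsilyl)but-3-yn-1-yl]magnesium bromide | C[Si](C)(C)C#CCC[Mg]Br | intermediate
8 | trimethylsilyl enol ether of the 3,4-trans conjugate adduct | CC(C)[C@@H]1CCC(O[Si](C)(C)C)=C[C@H]1CCC#C[Si](C)(C)C | intermediate
9 | (S)-4-isopropyl-3-[4-(trimethylsilyl)but-3-yn-1-yl]cyclohex-2-en-1-one | CC(C)[C@@H]1CCC(=O)C=C1CCC#C[Si](C)(C)C | intermediate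
10 | 6-(hydroxymethyl) enone, trans to isopropyl | CC(C)[C@@H]1C[C@@H](CO)C(=O)C=C1CCC#C[Si](C)(C)C | intermediate
11 | 6-(iodomethyl) enone, trans to isopropyl | CC(C)[C@@H]1C[C@@H](CI)C(=O)C=C1CCC#C[Si](C)(C)C | intermediate
12 | 5-endo-isopropyl-4-[4-(trimethylsilyl)but-3-yn-1-yl]bicyclo[2.2.1]heptan-2-one | CC(C)[C@@H]1C[C@@H]2C(=O)C[C@@]1(CCC#C[Si](C)(C)C)C2 | intermediate
13 | corresponding bicyclo[2.2.1]hept-2-en-2-yl triflate | CC(C)[C@@H]1C[C@@H]2C(OS(=O)(=O)C(F)(F)F)=C[C@@]1(CCC#C[Si](C)(C)C)C2 | intermediate
14 | 6-endo-isopropyl-1-[4-(trimethylsilyl)but-3-yn-1-yl]bicyclo[2.2.1]hept-2-ene | CC(C)[C@@H]1C[C@@H]2C=C[C@@]1(CCC#C[Si](C)(C)C)C2 | intermediate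
15 | 1-(but-3-yn-1-yl)-6-endo-isopropylbicyclo[2.2.1]hept-2-ene | CC(C)[C@@H]1C[C@@H]2C=C[C@@]1(CCC#C)C2 | intermediate
16 | (E)-alkenyl(dimethyl)alane from 15 | CC(C)[C@@H]1C[C@@H]2C=C[C@@]1(CC/C(C)=C/[Al](C)C)C2 | intermediate
17 | (E)-8-(6-endo-isopropylbicyclo[2.2.1]hept-2-en-1-yl)-6-methyloct-5-en-2-one | CC(C)[C@@H]1C[C@@H]2C=C[C@@]1(CC/C(C)=C/CCC(C)=O)C2 | intermediate
18 | methyl (E)-9-(6-endo-isopropylbicyclo[2.2.1]hept-2-en-1-yl)-7-methyl-3-oxonon-6-enoate | CC(C)[C@@H]1C[C@@H]2C=C[C@@]1(CC/C(C)=C/CCC(=O)CC(=O)OC)C2 | intermediate
19 | ring-A bromo β-keto ester with norbornenylethyl side chain | COC(=O)[C@@H]1C(=O)CC[C@H](Br)[C@@]1(C)CC[C@@]23C=C[C@@H](C[C@H]2C(C)C)C3 | intermediate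
20 | bridged β-keto δ-lactone | CC(C)[C@@H]1C[C@@H]2[C@H]3[C@@]4(C5=O)[C@](C)(CC[C@@]31C[C@H]2O5)[C@@H](Br)CCC4=O | intermediate
21 | hydroxy β-keto acid | CC(C)[C@@H]1C[C@@H]2[C@H]3[C@@]4(C(=O)O)[C@](C)(CC[C@@]31C[C@H]2O)[C@@H](Br)CCC4=O | intermediate
22 | bromo keto alcohol | CC(C)[C@@H]1C[C@@H]2[C@H]3[C@H]4[C@](C)(CC[C@@]31C[C@H]2O)[C@@H](Br)CCC4=O | intermediate
23 | CNP0317598.2 | CC(C)[C@@H]1C[C@@H]2[C@H]3[C@H]4[C@](C)(CC[C@@]31C[C@H]2O)[C@@H](Br)CC[C@@]4(C)O | target

**Step count and risks**
Total steps: 14. Longest linear sequence: 13 (steps 1 and 3–14; step 2 is a one-step side branch).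

Most likely to fail:

1. Step 12 (proposed new cascade). The radical may not close onto the hindered alkene carbon, or the cation may be trapped before or without the shift. Fallback with known chemistry, setting out from 19 and returning at 20: α-iodination (N-iodosuccinimide, Mg(ClO4)2) gives the α-iodo keto ester F1; iodine-atom-transfer radical cyclisation (Et3B/O2, Yb(OTf)3, CH2Cl2, −78 °C) gives the unrearranged secondary norbornyl iodide F2; AgOTf with 2,6-lutidine in wet acetone ionises the iodide in preference to the hindered secondary bromide, and the classical silver-assisted Wagner–Meerwein solvolysis with lactonisation delivers 20.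

2. Step 11 (proposed new catalyst-controlled bromocyclisation). Face selectivity or chemoselectivity over the norbornene may be poor. Fallback with known chemistry, setting out from 18 and returning at 19: cyclise with the achiral reagent Et2SBr·SbCl5Br (MeNO2, −25 °C). Because the norbornene part is already a single enantiomer, this gives 19 together with its ring-A diastereomer F3 (about 1:1), and the two are separated by chromatography.

3. Step 6 (radical bridging to a strained bicycle). Reduction of the iodide without cyclisation may compete. Fallback, setting out from 9 and returning at 12, builds the bridge by polar bond formation from the other end: copper-catalysed conjugate addition of (i-PrO)Me2SiCH2MgCl to 9 (anti to isopropyl) gives the silyl ketone F4; Tamao oxidation (KF, KHCO3, H2O2) gives the hydroxymethyl ketone F5; TsCl/pyridine gives the tosylate F6; LiN(i-Pr)2 (kinetic enolate at the unhindered α-methylene, THF, −78 °C → rt) closes the one-carbon bridge by intramolecular alkylation to 12.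

Further compounds
F1 | step 12 | α-iodo derivative of keto ester 19 (iodine on the carbon between ketone and ester, both epimers) | COC(=O)C1(I)C(=O)CC[C@H](Br)[C@@]1(C)CC[C@@]23C=C[C@@H](C[C@H]2C(C)C)C3
F2 | step 12 | unrearranged atom-transfer product (ring B closed, endo secondary iodide on the norbornane) | COC(=O)[C@@]14C(=O)CC[C@H](Br)[C@@]1(C)CC[C@@]23[C@H]4[C@@H](I)[C@@H](C[C@H]2C(C)C)C3
F3 | step 11 | ring-A diastereomer of 19 (opposite configuration at the C–Br and quaternary methyl centres) | COC(=O)[C@H]1C(=O)CC[C@@H](Br)[C@]1(C)CC[C@@]23C=C[C@@H](C[C@H]2C(C)C)C3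
F4 | step 6 | 3-[(isopropoxydimethylsilyl)methyl]-4-isopropyl-3-[4-(trimethylsilyl)but-3-yn-1-yl]cyclohexanone (silylmethyl trans to isopropyl) | CC(C)[C@@H]1CCC(=O)C[C@]1(C[Si](C)(C)OC(C)C)CCC#C[Si](C)(C)C
F5 | step 6 | 3-(hydroxymethyl)-4-isopropyl-3-[4-(trimethylsilyl)but-3-yn-1-yl]cyclohexanone | CC(C)[C@@H]1CCC(=O)C[C@]1(CO)CCC#C[Si](C)(C)C
F6 | step 6 | tosylate of F5 | CC(C)[C@@H]1CCC(=O)C[C@]1(COS(=O)(=O)c2ccc(C)cc2)CCC#C[Si](C)(C)C
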